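## The problem

The target is built from two bicyclic halves joined by a CH2–CH2 bridge. The left half is a 2,2-dimethyloxepan-3-ol trans-fused to a cyclohexane (rings A and B). The right half is a cis-fused decalin (rings C and D) in which ring C is a 2-methylcyclohex-2-enone that carries the bridge on its β-carbon.

Five stereocentres lie in the left half: the ring A carbinol, the angular methyl-bearing carbon, the neighbouring ether CH, the CH that carries the bridge and the ring B tertiary carbinol. Three lie in the right half: the two fusion CH and the ring D tertiary carbinol. The two sets are insulated by the bridge, so each half needs its own source of absolute configuration and the halves should be joined convergently.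

Within the left half the ether CH can direct the building of the adjacent quaternary carbon. Once ring A is closed, the rigid trans-fused bicycle fixes the bridge-bearing CH (equatorial, adjustable next to a ketone) and the tertiary carbinol (axial methyl, equatorial oxygen). In the right half a suprafacial cycloaddition gives the cis fusion, and ring C then shields one face of ring D, which determines the side on which the ring D carbinol oxygen enters.

The fragile points are:
- the two tertiary alcohols, which ionise under strong acid;
- the enone, whose γ-carbon is a fusion stereocentre and should therefore be unveiled last;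
- any ring C intermediate at the 2,4-dienone level, which would tautomerise to a phenol;
- 5-oxygenated cyclohexa-1,3-dienes, which can lose the oxygen and aromatise.

The enabling feature is the substitution of ring D. The CMe2 carbon sits on one fusion CH, the C(CH3)OH carbon on the other, and two CH2 groups lie between them. Taking the two CH2 groups out leaves a four-membered ring in which CMe2 and a carbonyl carbon span the fusion bond, which is the adduct of dimethylketene with a ring C alkene. Putting them back as a vinyl group on that carbonyl gives a 1-vinylcyclobutanol. Its alkoxy radical can open toward CMe2 and re-close through the vinyl terminus.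

## Retrosynthesis

**36 from 35 and 34.** The enone carbonyl of 36 is taken back to an allylic alcohol (35) and further to its silyl ether in 34. No skeletal bond is cut. This keeps the γ fusion centre away from base, keeps ring C from being a Michael acceptor during the organometallic steps, and leaves a stereocentre on ring C that can steer the cycloaddition. The forward steps are a global desilylation and a chemoselective allylic oxidation.

**34 from 33 and 32.** The C–CH3 and C–O bonds of the ring D carbinol are cut back to the ketone 32 via the exocyclic alkene 33. Direct methyl addition to 32 would come from the open face and give the wrong epimer. A peracid would attack the tetrasubstituted ring C alkene before the methylene group. A hydrogen-atom-transfer hydration reacts only with the 1,1-disubstituted alkene and delivers oxygen to the tertiary radical from the face of the fusion hydrogens.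

**32 from 31 (key disconnection).** The CMe2–CH2 bond of ring D is cut and CMe2 is reconnected to the carbonyl carbon, which gives the 1-vinylcyclobutanol 31. Annulations that build ring D by aldol or cycloaddition chemistry would have to create the quaternary CMe2 next to a fusion carbon and control the cis fusion separately. Here both come from one [2+2] step and ring D shrinks to a cyclobutane made from three small reagents. The forward reaction must cleave toward CMe2, close 6-endo, and spare the silyl ethers and the ring C alkene.

**31 from 29 and 30; 29 from 26 and 28.** The vinyl–carbinol bond is cut to the cyclobutanone 29 and vinylmagnesium bromide 30. The CMe2–CH and C(O)–CH bonds of 29 are cut to the diene 26 and dimethylketene 28, made in the flask from isobutyryl chloride 27. The polarity of the diene places the ketene carbonyl carbon on the diene terminus, so CMe2 lands on the fusion carbon next to the remaining tetrasubstituted alkene, which is the future enone alkene. The silyloxy centre of 26 has to direct the ketene to the opposite face.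

**26 from 25 and 23.** Dehydrogenating a 3-alkyl-2-methylcyclohexenone is not an option, because the linear dienone is a phenol tautomer and the reduced form offers no regiochemical handle. The diene terminus therefore enters as a ketone. The C–H bond at that carbon is traced back to the dienyl triflate 25 and on to the enone 23. The future enone oxygen is already present as the silyl ether stereocentre. The forward steps are a kinetic enolisation at the only α′-CH2 and a reduction of the C–OTf bond.

**23 from 19 and 20.** The bond between the bridge and the ring C sp2 carbon is cut. The forward reaction is a B-alkyl Suzuki–Miyaura coupling of the α-iodoenone 20 with the borate made from the iodide 19. It was preferred to an organolithium addition and carbonyl transposition because it leaves the ring C ketone in the place where the second double bond is needed, and it tolerates every group present. Both partners are far simpler than 23.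

**20 and ring B from 4; 4 from 1.** One enone, (S)-4-silyloxy-3-methylcyclohexenone 4, serves twice. In ring C it supplies the methyl-bearing alkene carbon and the controlling silyloxy centre; α-iodination gives 20. In ring B it supplies the angular carbon with its methyl group, the ether CH with its absolute configuration, and the ketone that later becomes the tertiary carbinol. 4 is traced through the silyl ether 3 and the allylic alcohol 2 to 2-methylcyclohex-2-enone 1 by allylic oxidation, silylation and enantioselective reduction.

**19 from 18, 17, 16, 15, 14 and 13.** The C–I bond goes back to the alcohol 18, and the 2-hydroxyethyl arm to the allyl group of 17 (one carbon removed). The ring B carbinol of 16 is cut at C–H and C–O to the spiro-epoxide 15, the alkene 14 and the ketone 13. Methyl addition to 13 would give the equatorial methyl epimer. The peracid instead approaches away from the axial angular methyl group. An allyl arm is used instead of an acetate arm because a free tertiary/primary 1,4-diol would close to a tetrahydrofuran on activation.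

**13 from 12 and 11.** The O–CMe2 bond of ring A is cut to the hydroxy epoxide 12, and the epoxide to the alkene 11. The ring A carbinol centre then comes from a reagent-controlled epoxidation, and the ring B hydroxyl opens the epoxide at its tertiary carbon. Closing ring A at another bond would cost more steps. The forward reaction must favour the 7-endo over the 6-exo mode.

**11 from 10, 7, 4, 5 and 8.** Two C–C bonds at the former enone carbons of 4 are cut. Conjugate addition of the Grignard reagent from 5-bromo-2-methylpent-2-ene 5, anti to the silyloxy group, creates the quaternary centre and gives the silyl enol ether 7. Allylation of the derived enolate with allyl bromide 8 gives 10, and desilylation gives 11.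

## Roads not taken

**Alternative 1:** a cation cascade that folds an acyclic chain into rings A and B. Farnesol A1 would be converted into the diepoxy tert-butyl carbonate A2. Me3SiOTf would open the terminal epoxide, the inner epoxide oxygen would bond to the CMe2 carbon, the 2,3-alkene would bond to the angular carbon, and the carbonate would trap the tertiary cation to give the cyclic carbonate A3.
- Merits: three bonds, two rings and four of the five left-half stereocentres arise in one step, three or four steps from A1. This is clearly shorter than the fourteen steps that lead to 19 in the chosen plan.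
- Weak points: the terminating alkene of A2 is an allylic carbonate and a poor π-nucleophile, so elimination, premature carbonate participation and boat-type closures compete. Both epoxides need the less common enantiomer of the epoxidation catalyst. A3 carries a one-carbon arm, so a homologation through a β-hydroxy aldehyde must follow. The cascade does nothing for rings C and D.
- Comparison: the chosen plan concedes step count in the left half. It sets against this that every left-half stereocentre has its own control element and can be corrected separately, that the two-carbon arm is installed directly, and that the strategic step is spent on ring D, where the cis fusion, the quaternary carbon and the tertiary carbinol are the harder problem.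

**Alternative 2:** ring A would be carried as a six-membered pyranone through the whole synthesis. At the end Me3SiCHN2 with BF3·OEt2 would insert a CH2 group between the carbonyl and the CH2 next to the angular carbon of the pyranone A4, to give the oxepan-3-one A5, which is then reduced.
- Merits: a six-membered ether is easier to close than a seven-membered one, so this road avoids the regiochemical risk of step 8. That is a real advantage.
- Weak points: the insertion is run on the most valuable intermediate, in the presence of an enone that can undergo dipolar addition with the diazo reagent and of tertiary silyl ethers that a boron Lewis acid can ionise. Over-homologation and epoxide formation are known side paths. The ring A carbinol must then be set by reducing a flexible oxepanone beside a second carbonyl group.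
- Comparison: the chosen plan fixes that carbinol by a reagent-controlled epoxidation in step 7 and takes its ring-closure risk early, on material that is easy to replace.

**Alternative 3:** ring B would be closed by a ketyl–alkene cyclisation. SmI2 would reduce the methyl ketone of the oxepane A6 and the ketyl would add 6-exo to the enoate on the angular carbon, giving the hydroxy ester A7.
- Merits: the tertiary carbinol, the adjacent CH and the two-carbon arm appear in one step, where the chosen plan needs allylation, methylenation, epoxidation and reduction. The trans relation of hydroxyl and arm is the one usually favoured.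
- Weak points: A6 is a monocyclic oxepane with a quaternary carbon, an adjacent ether CH and a remote carbinol. Its seven-membered ring must be closed without a ring B template, and its stereocentres must be set without the conformational control of a fused bicycle. The ester and tertiary alcohol of A7 then lead to the 1,4-diol that cyclises to a tetrahydrofuran when the arm is activated.
- Comparison: the chosen plan answers with one enone (4) used for both halves, with ring B serving as the template on which ring A is closed, and with an arm that is unveiled only after the tertiary alcohol is protected.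

Key step: step 21

Remarks on the chemistry:
- Locants of the left half follow 1-benzoxepine numbering (O1, C2 gem-dimethyl, C3 carbinol, C5a angular carbon, C6 bridge-bearing carbon, C7 tertiary carbinol, C9a ether CH).
- "LHE" stands for the group 2-[(3S,5aS,6S,7S,9aS)-2,2,5a,7-tetramethyl-3,7-bis(triethylsilyloxy)decahydro-1-benzoxepin-6-yl]ethyl.
- Compounds 10 to 12 are drawn as the 2S epimers. This centre is equilibrated in step 8.
- The carbinol configuration of 31 is lost in step 21 and is of no consequence.
- The L-fructose-derived epoxidation ketone is taken as purchasable or made from L-sorbose.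

## Route

Step 1
Reactants: 1 2-methylcyclohex-2-en-1-one
Product: 2 (S)-2-methylcyclohex-2-en-1-ol
Conditions: (R)-2-methyl-CBS-oxazaborolidine (10 mol %), BH3·SMe2, THF, −20 °C
Reagents that add atoms: none
Why: Corey–Bakshi–Shibata reduction; the methyl-substituted alkene carbon acts as the large group, so the (R)-catalyst should deliver hydride to the carbonyl face that gives the (S)-allylic alcohol, and 1,2-reduction is the normal course for enones.

Step 2
Reactants: 2 (S)-2-methylcyclohex-2-en-1-ol
Product: 3 (S)-tert-butyldimethyl[(2-methylcyclohex-2-en-1-yl)oxy]silane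
Conditions: TBSCl, imidazole, DMF, 25 °C
Reagents that add atoms: tert-butyldimethylsilyl chloride, CC(C)(C)[Si](C)(C)Cl
Why: Standard silylation of a secondary alcohol; the bulky silyl ether later directs the conjugate addition and the cycloaddition.

Step 3
Reactants: 3 (S)-tert-butyldimethyl[(2-methylcyclohex-2-en-1-yl)oxy]silane
Product: 4 (S)-4-(tert-butyldimethylsilyloxy)-3-methylcyclohex-2-en-1-one
Conditions: Rh2(cap)4 (1 mol %), t-BuOOH (70% aq.), K2CO3, CH2Cl2, 25 °C
Reagents that add atoms: tert-butyl hydroperoxide, CC(C)(C)OO
Why: Allylic C–H oxidation by tert-butylperoxy radicals; the ring CH2 is the only unhindered secondary allylic position, since the carbinol C–H is shielded by the silyl group, and its oxidation makes the stereocentre γ to the new ketone without touching it.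

Step 4
Reactants: 4 (S)-4-(tert-butyldimethylsilyloxy)-3-methylcyclohex-2-en-1-one; 5 5-bromo-2-methylpent-2-ene
Product: 7 (3S,4S)-4-(tert-butyldimethylsilyloxy)-3-methyl-3-(4-methylpent-3-en-1-yl)-1-(trimethylsilyloxy)cyclohex-1-ene (side chain trans to the silyloxy group), via 4-methylpent-3-enylmagnesium bromide 6 (not isolated)
Conditions: 5, Mg, THF; then CuBr·SMe2 (10 mol %), Me3SiCl, HMPA, THF, −78 °C, 4
Reagents that add atoms: chlorotrimethylsilane, C[Si](C)(C)Cl
Why: Copper-catalysed conjugate addition accelerated by the silyl chloride, the usual way to form a quaternary centre on a 3-methylcyclohexenone; the nucleophile should enter anti to the γ-silyloxy group, which puts the future ring A carbon trans to the ether oxygen, and the enolate is captured regiospecifically as the silyl enol ether.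

Step 5
Reactants: 7 silyl enol ether; 8 allyl bromide
Product: 10 (2S,3S,4S)-2-allyl-4-(tert-butyldimethylsilyloxy)-3-methyl-3-(4-methylpent-3-en-1-yl)cyclohexan-1-one, via lithium enolate 9 (not isolated)
Conditions: MeLi, THF, 0 °C; then 8, HMPA, −78 → 0 °C
Reagents that add atoms: none
Why: Methyllithium cleaves the O–Si bond to give the regiodefined lithium enolate, which is C-alkylated by the reactive allylic halide; the configuration of the new α-centre is not critical here because it is equilibrated in step 8.

Step 6
Reactants: 10 allyl ketone
Product: 11 (2S,3S,4S)-2-allyl-4-hydroxy-3-methyl-3-(4-methylpent-3-en-1-yl)cyclohexan-1-one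
Conditions: HF·pyridine, THF, 0 → 25 °C
Reagents that add atoms: none
Why: Fluoride-mediated cleavage of the hindered secondary silyl ether; ketone and alkenes are inert, and the freed hydroxyl is the nucleophile for ring A.

Step 7
Reactants: 11 hydroxy ketone
Product: 12 (2S,3S,4S)-2-allyl-3-{2-[(2S)-3,3-dimethyloxiran-2-yl]ethyl}-4-hydroxy-3-methylcyclohexan-1-one
Conditions: L-fructose-derived Shi ketone (30 mol %), KHSO5 (as 2KHSO5·KHSO4·K2SO4), K2CO3, Bu4NHSO4, Na2B4O7 buffer, MeCN/CH2(OMe)2/H2O, 0 °C
Reagents that add atoms: potassium peroxymonosulfate, [K+].[O-]S(=O)(=O)OO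
Why: Shi asymmetric epoxidation; the chiral dioxirane oxidises the electron-rich trisubstituted alkene far faster than the terminal allyl alkene, and the L-configured ketone should give the (S)-epoxide, which fixes the ring A carbinol centre by reagent control.

Step 8
Reactants: 12 hydroxy epoxide
Product: 13 (3S,5aS,6S,9aS)-6-allyl-3-hydroxy-2,2,5a-trimethyl-3,4,5,5a,6,8,9,9a-octahydro-1-benzoxepin-7(2H)-one (trans-fused)
Conditions: CSA (10 mol %), CH2Cl2, 0 °C; then DBU, 25 °C
Reagents that add atoms: none
Why: Acid-catalysed intramolecular epoxide opening in the 7-endo mode; the ring B hydroxyl should attack the tertiary CMe2 carbon, which carries the positive charge best and is not hindered toward an SN1-like opening, while the CH–O bond stays intact so the carbinol keeps its configuration. DBU then equilibrates the α-carbon to the equatorial allyl epimer of the rigid trans-fused bicycle.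

Step 9
Reactants: 13 bicyclic ketone
Product: 14 (3S,5aS,9aS)-6-allyl-2,2,5a-trimethyl-7-methylenedecahydro-1-benzoxepin-3-ol (allyl cis to the 5a-methyl group)
Conditions: Ph3PCH3Br, KOt-Bu, toluene, 80 °C
Reagents that add atoms: methyltriphenylphosphonium bromide, C[P+](c1ccccc1)(c1ccccc1)c1ccccc1.[Br-]
Why: Wittig methylenation of a hindered but unconjugated ketone; excess ylide covers the free hydroxyl, and the α-centre is already in its thermodynamic configuration.

Step 10
Reactants: 14 exocyclic alkene
Product: 15 spiro-epoxide of 14 at C7 (oxirane oxygen equatorial and trans to the 5a-methyl group)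
Conditions: mCPBA, NaHCO3, CH2Cl2, 0 °C
Reagents that add atoms: 3-chloroperbenzoic acid, OOC(=O)c1cccc(Cl)c1
Why: Prilezhaev epoxidation; the 1,1-disubstituted alkene reacts faster than the monosubstituted allyl group, and the peracid should approach from the equatorial side, away from the axial angular methyl group, which sets the C7 configuration.

Step 11
Reactants: 15 spiro-epoxide
Product: 16 (3S,5aS,6S,7S,9aS)-6-allyl-2,2,5a,7-tetramethyldecahydro-1-benzoxepine-3,7-diol
Conditions: LiAlH4, THF, 0 → 25 °C
Reagents that add atoms: none
Why: Hydride opens the epoxide at its CH2 terminus by SN2 attack and leaves the axial methyl group and the equatorial tertiary alcohol; the stereocentre was fixed in step 10.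

Step 12
Reactants: 16 diol
Product: 17 (3S,5aS,6S,7S,9aS)-6-allyl-2,2,5a,7-tetramethyl-3,7-bis(triethylsilyloxy)decahydro-1-benzoxepine
Conditions: Et3SiOTf, 2,6-lutidine, CH2Cl2, −40 → 0 °C
Reagents that add atoms: triethylsilyl trifluoromethanesulfonate, CC[Si](CC)(CC)OS(=O)(=O)C(F)(F)F
Why: The silyl triflate silylates the hindered secondary and the tertiary alcohol in one operation; the tertiary alcohol must be capped before the primary alcohol is unveiled, since a free 1,4-diol would close to a tetrahydrofuran on activation, and before the alkoxy radical step.

Step 13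
Reactants: 17 bis(silyl ether)
Product: 18 2-[(3S,5aS,6S,7S,9aS)-2,2,5a,7-tetramethyl-3,7-bis(triethylsilyloxy)decahydro-1-benzoxepin-6-yl]ethanol
Conditions: O3, CH2Cl2/MeOH, −78 °C; then NaBH4, −78 → 0 °C
Reagents that add atoms: ozone, [O-][O+]=O
Why: Ozonolysis with reductive work-up shortens the allyl group to the 2-hydroxyethyl arm; the terminal alkene is the only alkene left and silyl ethers are stable to both reagents.

Step 14
Reactants: 18 primary alcohol
Product: 19 (3S,5aS,6S,7S,9aS)-6-(2-iodoethyl)-2,2,5a,7-tetramethyl-3,7-bis(triethylsilyloxy)decahydro-1-benzoxepine (LHE iodide)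
Conditions: I2, PPh3, imidazole, CH2Cl2, 0 → 25 °C
Reagents that add atoms: iodine, II
Why: Appel-type iodination of a primary alcohol through its alkoxyphosphonium salt; imidazole buffers the medium so that the silyl ethers survive.

Step 15
Reactants: 4 (S)-4-(tert-butyldimethylsilyloxy)-3-methylcyclohex-2-en-1-one
Product: 20 (S)-4-(tert-butyldimethylsilyloxy)-2-iodo-3-methylcyclohex-2-en-1-one
Conditions: I2, DMAP (20 mol %), K2CO3, THF/H2O, 25 °C
Reagents that add atoms: iodine, II
Why: α-Iodination of an enone by amine-catalysed conjugate addition, iodination of the enolate and elimination, a sequence that also works for β-substituted cyclohexenones; the stereocentre is not involved.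

Step 16
Reactants: 19 LHE iodide; 20 α-iodoenone
Product: 23 (S)-4-(tert-butyldimethylsilyloxy)-3-methyl-2-(LHE)cyclohex-2-en-1-one, via primary alkyllithium 21 (not isolated), via lithium alkylmethoxyborate 22 (not isolated)
Conditions: 19, t-BuLi (2.1 equiv), Et2O, −78 °C; B-methoxy-9-BBN, THF, −78 → 25 °C; then 20, PdCl2(dppf) (5 mol %), AsPh3, K3PO4 (aq.), DMF, 25 °C
Reagents that add atoms: none
Why: Iodine–lithium exchange and capture by the borinate give an alkylborate that undergoes B-alkyl Suzuki–Miyaura coupling with the α-iodoenone; the sp3–sp2 bond forms under mild basic conditions that tolerate the ketone and all silyl ethers, and no stereocentre takes part.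

Step 17
Reactants: 23 coupled enone
Product: 25 (S)-4-(tert-butyldimethylsilyloxy)-5-methyl-6-(LHE)cyclohexa-1,5-dien-1-yl trifluoromethanesulfonate, via lithium dienolate 24 (not isolated)
Conditions: LDA, THF, −78 °C; then PhNTf2, −78 → 0 °C
Reagents that add atoms: N-phenylbis(trifluoromethanesulfonimide), O=S(=O)(N(c1ccccc1)S(=O)(=O)C(F)(F)F)C(F)(F)F
Why: Kinetic deprotonation at the only α′-CH2 gives the cross-conjugated dienolate, which is O-triflated; γ-deprotonation is slower at −78 °C, and loss of the β-silyloxy group from the cold enolate is not expected.

Step 18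
Reactants: 25 dienyl triflate
Product: 26 (S)-tert-butyldimethyl{[2-methyl-3-(LHE)cyclohexa-2,4-dien-1-yl]oxy}silane
Conditions: Pd(OAc)2 (5 mol %), PPh3, HCO2H, Bu3N, DMF, 60 °C
Reagents that add atoms: none
Why: Palladium-catalysed formate reduction of an enol triflate (oxidative addition, formate decarboxylation, reductive elimination) replaces C–OTf by C–H and gives the cyclohexa-1,3-diene; the amine-buffered medium guards against loss of silanol and aromatisation.

Step 19
Reactants: 26 diene; 27 isobutyryl chloride
Product: 29 4-(tert-butyldimethylsilyloxy)-3,8,8-trimethyl-2-(LHE)bicyclo[4.2.0]oct-2-en-7-one (cis-fused; silyloxy group on the face opposite to the cyclobutanone), via dimethylketene 28 (not isolated)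
Conditions: 27 (slow addition), Et3N, toluene, 100 °C
Reagents that add atoms: none
Why: Thermal [2+2] cycloaddition of dimethylketene, formed by dehydrochlorination, with the less substituted double bond of the diene. The ketene carbonyl carbon bonds to the diene terminus because the developing positive charge is then allylic, so CMe2 ends on the fusion carbon next to the tetrasubstituted alkene. Suprafacial addition gives the cis fusion, and approach anti to the pseudoaxial silyloxy group should set both fusion centres.

Step 20
Reactants: 29 cyclobutanone; 30 vinylmagnesium bromide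
Product: 31 4-(tert-butyldimethylsilyloxy)-3,8,8-trimethyl-2-(LHE)-7-vinylbicyclo[4.2.0]oct-2-en-7-ol (vinyl on the convex face)
Conditions: 30, CeCl3, THF, −78 °C
Reagents that add atoms: none
Why: 1,2-Addition of the vinyl nucleophile to the strained ketone from the convex face; CeCl3 suppresses enolisation at the α fusion carbon, and the carbinol configuration is irrelevant for the next step.

Step 21
Reactants: 31 1-vinylcyclobutanol
Product: 32 7-(tert-butyldimethylsilyloxy)-4,4,6-trimethyl-5-(LHE)-3,4,4a,7,8,8a-hexahydronaphthalen-1(2H)-one (cis-fused; silyloxy group cis to the fusion hydrogens)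
Conditions: [Ir(dF(CF3)ppy)2(bpy)]PF6 (2 mol %), Bu4N[O2P(OBu)2] (25 mol %), PhCF3, blue LEDs, 25 °C
Reagents that add atoms: none
Why: The excited trivalent iridium complex and the phosphate base remove an electron and a proton from the O–H bond of 31 in a proton-coupled electron transfer and give the alkoxy radical. β-Scission then cleaves the cyclobutane bond to the CMe2 carbon, which releases the ring strain, forms a tertiary radical and leaves a vinyl ketone on the neighbouring fusion carbon. The tertiary radical adds to the terminal enone carbon in a 6-endo-trig closure that forms the CMe2–CH2 bond and ring D, whereas 5-exo attack would give an unstabilised primary radical. The α-keto radical is reduced by the divalent iridium complex and protonated by the phosphoric acid, so the step is a redox-neutral isomerisation. The closest known reaction type is the photoredox ring expansion of 1-alkenylcycloalkanols by two carbons through alkoxy radical scission and recyclisation. No stereocentre is formed, and the two fusion centres are never part of a radical and keep the cis relation from step 19. The step needs scission toward CMe2 and not toward the fusion CH, which the tertiary radical secures, and 6-endo closure, which the match of a nucleophilic radical with the enone β-carbon secures. No thiol is added, so that the tertiary radical is not reduced before it cyclises, every other hydroxyl is silylated, and the mildly oxidising catalyst should spare the tetrasubstituted alkene.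

Step 22
Reactants: 32 ring D ketone
Product: 33 tert-butyldimethyl{[3,5,5-trimethyl-8-methylene-4-(LHE)-1,2,4a,5,6,7,8,8a-octahydronaphthalen-2-yl]oxy}silane (cis-fused; configuration as in 32)
Conditions: Cp2TiMe2, toluene, 70 °C, dark
Reagents that add atoms: dimethyltitanocene, [CH3-].[CH3-].[Ti+4].c1cc[cH-]c1.c1cc[cH-]c1
Why: Petasis methylenation; the titanium carbene formed on heating olefinates the hindered ketone under non-basic conditions, so the α fusion centre is not epimerised as it could be with a phosphorus ylide.

Step 23
Reactants: 33 exocyclic alkene
Product: 34 7-(tert-butyldimethylsilyloxy)-1,4,4,6-tetramethyl-5-(LHE)-1,2,3,4,4a,7,8,8a-octahydronaphthalen-1-ol (cis-fused; tertiary hydroxyl cis to the fusion hydrogens)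
Conditions: Mn(dpm)3 (10 mol %), PhSiH3, O2 (1 atm), i-PrOH/CH2Cl2, 0 °C
Reagents that add atoms: dioxygen, O=O
Why: Mukaiyama hydration; a manganese hydride transfers a hydrogen atom to the terminal CH2 and the tertiary radical is captured by O2. Only the 1,1-disubstituted alkene reacts, whereas a peracid would choose the tetrasubstituted ring C alkene. Oxygen should be taken up on the face of the fusion hydrogens because ring C covers the other face in either chair of ring D.

Step 24
Reactants: 34 tris(silyl ether)
Product: 35 tetraol (36 with the ring C carbonyl as the allylic alcohol; hydroxyl cis to the fusion hydrogens)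
Conditions: HF·pyridine, pyridine, THF, 0 → 25 °C
Reagents that add atoms: none
Why: Buffered fluoride cleaves the two triethylsilyl ethers and the allylic tert-butyldimethylsilyl ether; the medium is too weakly acidic to ionise the tertiary or allylic alcohols.

Step 25
Reactants: 35 tetraol
Product: 36 target
Conditions: MnO2, CH2Cl2, 25 °C
Reagents that add atoms: none
Why: MnO2 oxidises only the allylic alcohol and leaves the saturated secondary and the tertiary alcohols; the neutral conditions keep the γ fusion centre of the new enone.

## Compound list

1 | 2-methylcyclohex-2-en-1-one | CC1=CCCCC1=O | starting material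
2 | (S)-2-methylcyclohex-2-en-1-ol | O[C@H]1CCCC=C1C | intermediate
3 | (S)-tert-butyldimethyl[(2-methylcyclohex-2-en-1-yl)oxy]silane | CC(C)(C)[Si](C)(C)O[C@H]1CCCC=C1C | intermediate
4 | (S)-4-(tert-butyldimethylsilyloxy)-3-methylcyclohex-2-en-1-one | CC(C)(C)[Si](C)(C)O[C@H]1CCC(=O)C=C1C | intermediate
5 | 5-bromo-2-methylpent-2-ene | CC(C)=CCCBr | starting material
6 | 4-methylpent-3-enylmagnesium bromide | CC(C)=CCC[Mg]Br | intermediate
7 | (3S,4S)-4-(tert-butyldimethylsilyloxy)-3-methyl-3-(4-methylpent-3-en-1-yl)-1-(trimethylsilyloxy)cyclohex-1-ene | C[Si](C)(C)OC1=C[C@](C)(CCC=C(C)C)[C@@H](O[Si](C)(C)C(C)(C)C)CC1 | intermediate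
8 | allyl bromide | C=CCBr | starting material
9 | lithium enolate of the ketone corresponding to 7 | [Li]OC1=C[C@](C)(CCC=C(C)C)[C@@H](O[Si](C)(C)C(C)(C)C)CC1 | intermediate
10 | (2S,3S,4S)-2-allyl-4-(tert-butyldimethylsilyloxy)-3-methyl-3-(4-methylpent-3-en-1-yl)cyclohexan-1-one | C=CC[C@@H]1C(=O)CC[C@H](O[Si](C)(C)C(C)(C)C)[C@@]1(C)CCC=C(C)C | intermediate
11 | (2S,3S,4S)-2-allyl-4-hydroxy-3-methyl-3-(4-methylpent-3-en-1-yl)cyclohexan-1-one | C=CC[C@@H]1C(=O)CC[C@H](O)[C@@]1(C)CCC=C(C)C | intermediate
12 | (2S,3S,4S)-2-allyl-3-{2-[(2S)-3,3-dimethyloxiran-2-yl]ethyl}-4-hydroxy-3-methylcyclohexan-1-one | C=CC[C@@H]1C(=O)CC[C@H](O)[C@@]1(C)CC[C@@H]1OC1(C)C | intermediate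
13 | (3S,5aS,6S,9aS)-6-allyl-3-hydroxy-2,2,5a-trimethyl-3,4,5,5a,6,8,9,9a-octahydro-1-benzoxepin-7(2H)-one | C=CC[C@H]2[C@]3(C)CC[C@H](O)C(C)(C)O[C@H]3CCC2=O | intermediate
14 | 6-allyl-2,2,5a-trimethyl-7-methylenedecahydro-1-benzoxepin-3-ol (3S,5aS,9aS; allyl cis to 5a-methyl) | C=CC[C@H]2[C@]3(C)CC[C@H](O)C(C)(C)O[C@H]3CCC2=C | intermediate
15 | spiro-epoxide of 14 at C7 (oxirane oxygen trans to 5a-methyl) | C=CC[C@H]2[C@]3(C)CC[C@H](O)C(C)(C)O[C@H]3CC[C@@]21CO1 | intermediate
16 | (3S,5aS,6S,7S,9aS)-6-allyl-2,2,5a,7-tetramethyldecahydro-1-benzoxepine-3,7-diol | C=CC[C@H]2[C@]3(C)CC[C@H](O)C(C)(C)O[C@H]3CC[C@]2(C)O | intermediate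
17 | (3S,5aS,6S,7S,9aS)-6-allyl-2,2,5a,7-tetramethyl-3,7-bis(triethylsilyloxy)decahydro-1-benzoxepine | C=CC[C@H]2[C@]3(C)CC[C@H](O[Si](CC)(CC)CC)C(C)(C)O[C@H]3CC[C@]2(C)O[Si](CC)(CC)CC | intermediate
18 | 2-[(3S,5aS,6S,7S,9aS)-2,2,5a,7-tetramethyl-3,7-bis(triethylsilyloxy)decahydro-1-benzoxepin-6-yl]ethanol | OCC[C@H]2[C@]3(C)CC[C@H](O[Si](CC)(CC)CC)C(C)(C)O[C@H]3CC[C@]2(C)O[Si](CC)(CC)CC | intermediate
19 | (3S,5aS,6S,7S,9aS)-6-(2-iodoethyl)-2,2,5a,7-tetramethyl-3,7-bis(triethylsilyloxy)decahydro-1-benzoxepine | ICC[C@H]2[C@]3(C)CC[C@H](O[Si](CC)(CC)CC)C(C)(C)O[C@H]3CC[C@]2(C)O[Si](CC)(CC)CC | intermediate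
20 | (S)-4-(tert-butyldimethylsilyloxy)-2-iodo-3-methylcyclohex-2-en-1-one | CC(C)(C)[Si](C)(C)O[C@H]1CCC(=O)C(I)=C1C | intermediate
21 | primary alkyllithium from 19 | [Li]CC[C@H]2[C@]3(C)CC[C@H](O[Si](CC)(CC)CC)C(C)(C)O[C@H]3CC[C@]2(C)O[Si](CC)(CC)CC | intermediate
22 | lithium B-(LHE)-B-methoxy-9-borabicyclo[3.3.1]nonan-9-uide | [Li+].CO[B-]1(CC[C@H]2[C@]3(C)CC[C@H](O[Si](CC)(CC)CC)C(C)(C)O[C@H]3CC[C@]2(C)O[Si](CC)(CC)CC)C4CCCC1CCC4 | intermediate
23 | (S)-4-(tert-butyldimethylsilyloxy)-3-methyl-2-(LHE)cyclohex-2-en-1-one | CC1=C(CC[C@H]3[C@]4(C)CC[C@H](O[Si](CC)(CC)CC)C(C)(C)O[C@H]4CC[C@]3(C)O[Si](CC)(CC)CC)C(=O)CC[C@@H]1O[Si](C)(C)C(C)(C)C | intermediate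
24 | lithium cross-conjugated dienolate of 23 | CC1=C(CC[C@H]3[C@]4(C)CC[C@H](O[Si](CC)(CC)CC)C(C)(C)O[C@H]4CC[C@]3(C)O[Si](CC)(CC)CC)C(O[Li])=CC[C@@H]1O[Si](C)(C)C(C)(C)C | intermediate
25 | (S)-4-(tert-butyldimethylsilyloxy)-5-methyl-6-(LHE)cyclohexa-1,5-dien-1-yl trifluoromethanesulfonate | CC1=C(CC[C@H]3[C@]4(C)CC[C@H](O[Si](CC)(CC)CC)C(C)(C)O[C@H]4CC[C@]3(C)O[Si](CC)(CC)CC)C(OS(=O)(=O)C(F)(F)F)=CC[C@@H]1O[Si](C)(C)C(C)(C)C | intermediate
26 | (S)-tert-butyldimethyl{[2-methyl-3-(LHE)cyclohexa-2,4-dien-1-yl]oxy}silane | CC1=C(CC[C@H]3[C@]4(C)CC[C@H](O[Si](CC)(CC)CC)C(C)(C)O[C@H]4CC[C@]3(C)O[Si](CC)(CC)CC)C=CC[C@@H]1O[Si](C)(C)C(C)(C)C | intermediate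
27 | isobutyryl chloride | CC(C)C(=O)Cl | starting material
28 | dimethylketene | CC(C)=C=O | intermediate
29 | 4-(tert-butyldimethylsilyloxy)-3,8,8-trimethyl-2-(LHE)bicyclo[4.2.0]oct-2-en-7-one (cis-fused; silyloxy anti to the cyclobutanone) | O=C1C(C)(C)[C@@H]2C(CC[C@H]3[C@]4(C)CC[C@H](O[Si](CC)(CC)CC)C(C)(C)O[C@H]4CC[C@]3(C)O[Si](CC)(CC)CC)=C(C)[C@@H](O[Si](C)(C)C(C)(C)C)C[C@H]12 | intermediate
30 | vinylmagnesium bromide | C=C[Mg]Br | starting material
31 | 4-(tert-butyldimethylsilyloxy)-3,8,8-trimethyl-2-(LHE)-7-vinylbicyclo[4.2.0]oct-2-en-7-ol (vinyl on the convex face) | C=C[C@@]1(O)C(C)(C)[C@@H]2C(CC[C@H]3[C@]4(C)CC[C@H](O[Si](CC)(CC)CC)C(C)(C)O[C@H]4CC[C@]3(C)O[Si](CC)(CC)CC)=C(C)[C@@H](O[Si](C)(C)C(C)(C)C)C[C@H]12 | intermediate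
32 | 7-(tert-butyldimethylsilyloxy)-4,4,6-trimethyl-5-(LHE)-3,4,4a,7,8,8a-hexahydronaphthalen-1(2H)-one (cis-fused) | CC1=C(CC[C@H]3[C@]4(C)CC[C@H](O[Si](CC)(CC)CC)C(C)(C)O[C@H]4CC[C@]3(C)O[Si](CC)(CC)CC)[C@@H]2[C@H](C[C@@H]1O[Si](C)(C)C(C)(C)C)C(=O)CCC2(C)C | intermediate
33 | 1-methylene analogue of 32 | CC1=C(CC[C@H]3[C@]4(C)CC[C@H](O[Si](CC)(CC)CC)C(C)(C)O[C@H]4CC[C@]3(C)O[Si](CC)(CC)CC)[C@@H]2[C@H](C[C@@H]1O[Si](C)(C)C(C)(C)C)C(=C)CCC2(C)C | intermediate
34 | 7-(tert-butyldimethylsilyloxy)-1,4,4,6-tetramethyl-5-(LHE)-1,2,3,4,4a,7,8,8a-octahydronaphthalen-1-ol (hydroxyl cis to the fusion hydrogens) | CC1=C(CC[C@H]3[C@]4(C)CC[C@H](O[Si](CC)(CC)CC)C(C)(C)O[C@H]4CC[C@]3(C)O[Si](CC)(CC)CC)[C@@H]2[C@H](C[C@@H]1O[Si](C)(C)C(C)(C)C)[C@@](C)(O)CCC2(C)C | intermediate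
35 | tetraol (ring C allylic alcohol of the target) | CC1=C(CC[C@H]3[C@]4(C)CC[C@H](O)C(C)(C)O[C@H]4CC[C@]3(C)O)[C@@H]2[C@H](C[C@@H]1O)[C@@](C)(O)CCC2(C)C | intermediate
36 | target | CC1=C(CC[C@H]2[C@]3(C)CC[C@H](O)C(C)(C)O[C@H]3CC[C@]2(C)O)[C@@H]2[C@H](CC1=O)[C@@](C)(O)CCC2(C)C | target

## Step count and risks

Total step count: 25 steps. Longest linear sequence: 24 steps (steps 1 to 14 and 16 to 25; step 15 is a one-step branch from 4).

Least certain steps:

**Step 21 (key step).** The hydrogen-atom and electron removal from the O–H bond is uphill with a mildly oxidising catalyst and may be slow. The tertiary radical may be reduced before it cyclises. A stronger photooxidant could instead oxidise the tetrasubstituted ring C alkene. The fallback separates radical generation from ring closure with stoichiometric reagents. It sets out from 31: PhI(OAc)2 and I2 under visible light form the hypoiodite, whose alkoxy radical undergoes the same β-scission, and the tertiary radical is captured by iodine to give the ring-opened tertiary iodide vinyl ketone F1. Bu3SnH with AIBN in benzene at 80 °C then regenerates the tertiary radical, which closes 6-endo onto the enone and is reduced by the stannane. The sequence returns to the route at 32. It is the fallback and not the first choice because iodine may touch the ring C alkene.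

**Step 8.** The hydroxyl may attack the secondary epoxide carbon in the 6-exo mode and give a tetrahydropyran. The activated epoxide may also rearrange by hydride shift. The fallback makes the regiochemistry unambiguous by changing the electrophile. It sets out from 12: Cp2TiCl (trivalent titanium, from Cp2TiCl2 and Mn) opens the epoxide to the tertiary radical and eliminates to the isopropenyl carbinol F2, with the carbinol configuration retained. Hg(OCOCF3)2 in CH2Cl2 then adds the ring B hydroxyl to the tertiary carbon of the 1,1-disubstituted alkene (Markovnikov, 7-exo) to give the organomercurial F3. NaBH4 removes mercury and restores the gem-dimethyl group, and after the DBU equilibration the sequence returns at 13. The terminal allyl alkene reacts with divalent mercury more slowly than the 1,1-disubstituted alkene.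

**Step 19.** Dimerisation of the ketene may outrun addition to a hindered diene, facial selectivity may be poor, and 26 may lose silanol and aromatise on heating. The fallback uses a more electrophilic two-carbon partner at low temperature. It sets out from 26: the keteniminium salt made from N,N-dimethylisobutyramide, Tf2O and 2,4,6-collidine in CH2Cl2 adds to the same double bond with the same regiochemistry to give the cyclobutaniminium triflate F4. Aqueous NaHCO3 hydrolyses it, and the sequence returns at 29.

**Step 23.** The planar tertiary radical may take up oxygen with poor facial selectivity, or be reduced to the methyl compound. The fallback replaces the radical by an ionic Markovnikov hydration. It sets out from 33: Hg(OAc)2 in THF/H2O forms the mercurinium ion on the unhindered methylene group, and water adds to the tertiary carbon from the open face to give the hydroxy organomercurial F5. NaBH4 removes mercury, and the sequence returns at 34.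

**Step 3.** Hydrogen abstraction may occur at the carbinol C–H or at the methyl group, which would give desilylated enone or regioisomers. The fallback moves the oxygen by an epoxide-based transposition in which every step is regiodefined. It sets out from 3: mCPBA gives the epoxide F6 anti to the silyloxy group. PhSeNa (from PhSeSePh and NaBH4) opens it at the less substituted carbon to give the hydroxy selenide F7. H2O2 oxidises the selenide, and syn elimination away from the carbinol gives the tertiary allylic alcohol F8. Pyridinium chlorochromate (C5H5NH)[CrO3Cl] effects the oxidative 1,3-transposition, and the sequence returns at 4.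

## Further compounds

F1 | step 21 | ring-opened tertiary iodide vinyl ketone from 31 | CC1=C(CC[C@H]3[C@]4(C)CC[C@H](O[Si](CC)(CC)CC)C(C)(C)O[C@H]4CC[C@]3(C)O[Si](CC)(CC)CC)[C@H]([C@H](C[C@@H]1O[Si](C)(C)C(C)(C)C)C(=O)C=C)C(C)(C)I
F2 | step 8 | (2S,3S,4S)-2-allyl-4-hydroxy-3-[(3S)-3-hydroxy-4-methylpent-4-en-1-yl]-3-methylcyclohexan-1-one | C=CC[C@@H]1C(=O)CC[C@H](O)[C@@]1(C)CC[C@H](O)C(C)=C
F3 | step 8 | organomercurial trifluoroacetate of the oxepane (mixture at C2) | C=CC[C@H]2[C@]3(C)CC[C@H](O)C(C)(C[Hg]OC(=O)C(F)(F)F)O[C@H]3CCC2=O
F4 | step 19 | N,N-dimethylcyclobutaniminium triflate corresponding to 29 | C[N+](C)=C1C(C)(C)[C@@H]2C(CC[C@H]3[C@]4(C)CC[C@H](O[Si](CC)(CC)CC)C(C)(C)O[C@H]4CC[C@]3(C)O[Si](CC)(CC)CC)=C(C)[C@@H](O[Si](C)(C)C(C)(C)C)C[C@H]12.[O-]S(=O)(=O)C(F)(F)F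
F5 | step 23 | hydroxy organomercurial acetate from 33 | CC1=C(CC[C@H]3[C@]4(C)CC[C@H](O[Si](CC)(CC)CC)C(C)(C)O[C@H]4CC[C@]3(C)O[Si](CC)(CC)CC)[C@@H]2[C@H](C[C@@H]1O[Si](C)(C)C(C)(C)C)[C@@](C[Hg]OC(C)=O)(O)CCC2(C)C
F6 | step 3 | epoxide of 3 (oxygen anti to the silyloxy group) | CC(C)(C)[Si](C)(C)O[C@H]1CCC[C@@H]2O[C@]12C
F7 | step 3 | 2-(tert-butyldimethylsilyloxy)-1-methyl-6-(phenylselanyl)cyclohexan-1-ol | CC(C)(C)[Si](C)(C)O[C@H]1CCC[C@@H]([Se]c2ccccc2)[C@]1(C)O
F8 | step 3 | 6-(tert-butyldimethylsilyloxy)-1-methylcyclohex-2-en-1-ol | CC(C)(C)[Si](C)(C)O[C@H]1CCC=C[C@]1(C)O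
A1 | alternative 1 | (2E,6E)-farnesol | CC(C)=CCC/C(C)=C/CC/C(C)=C/CO
A2 | alternative 1 | (2E)-6,7:10,11-diepoxyfarnesyl tert-butyl carbonate | CC(C)(C)OC(=O)OC/C=C(\C)CC[C@@H]1O[C@@]1(C)CC[C@@H]1OC1(C)C
A3 | alternative 1 | ring A/B cyclic carbonate | O=C1OC[C@H]2[C@]3(C)CC[C@H](O)C(C)(C)O[C@H]3CC[C@]2(C)O1
A4 | alternative 2 | pyranone of the full skeleton | CC1=C(CC[C@H]2[C@]3(C)CC(=O)C(C)(C)O[C@H]3CC[C@]2(C)O[Si](C)(C)C)[C@@H]2[C@H](CC1=O)[C@@](C)(O[Si](C)(C)C)CCC2(C)C
A5 | alternative 2 | oxepan-3-one of the full skeleton | CC1=C(CC[C@H]2[C@]3(C)CCC(=O)C(C)(C)O[C@H]3CC[C@]2(C)O[Si](C)(C)C)[C@@H]2[C@H](CC1=O)[C@@](C)(O[Si](C)(C)C)CCC2(C)C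
A6 | alternative 3 | oxepane keto enoate | COC(=O)/C=C/[C@]1(C)CC[C@H](O[Si](C)(C)C(C)(C)C)C(C)(C)O[C@H]1CCC(C)=O
A7 | alternative 3 | ring A/B hydroxy ester | COC(=O)C[C@H]2[C@]3(C)CC[C@H](O[Si](C)(C)C(C)(C)C)C(C)(C)O[C@H]3CC[C@]2(C)O
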